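The north-east run had lost 36.9% of its electrophile by 25.0 min, and I started there.

| flask | electrophile | nucleophile | solid base | remark | time |
|---|---|---|---|---|---|
| south | 0.17 M | 1.5 equiv | 0.30 equiv | run made earlier |  |
| north-east | 0.50 M | 1.5 equiv | 0.30 equiv | run made earlier |  |
| Wednesday's | 0.25 M | 3.00 equiv | 0.300 equiv |  | 2.0 h |
| Saturday's | 0.25 M | 1.50 equiv | 0.300 equiv |  | 2.0 h |

| run | time / min | electrophile / % | target / % |
|---|---|---|---|
| south | 2.00 | 98.9 | 1.6 |
| south | 4.00 | 97.4 | 3.8 |
| south | 6.00 | 95.4 | 4.6 |
| south | 12.0 | 91.6 | 8.5 |
| south | 25.0 | 81.1 | 16.9 |
| north-east | 5.00 | 90.8 | 10.1 |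
| north-east | 10.0 | 81.2 | 18.7 |
| north-east | 15.0 | 74.4 | 26.4 |
| north-east | 20.0 | 67.0 | 31.7 |
| north-east | 25.0 | 63.1 | 37.9 |

(standard deviation of a reading: 0.5 percentage points)

- for target the idle adduct is counted in
- as a solid, counted per litre of solution: solid base
- what was read earlier has a scatter of 0.5 percentage points, one standard deviation
- on the list of suspects stand: electrophile + nucleophile -> acid set free + target; nucleophile + acid set free <-> protonated nucleophile; acid set free + free base <-> salt of the base; solid base <-> free base; free base + target <-> idle adduct
- at the start none of the solid base is in solution

1. part of the electrophile that has reacted at the end, Wednesday's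
2. part of the electrophile that has reacted at the end, Saturday's
3. what raising the equivalents of nucleophile from its lowest to its highest value here does to the part of the electrophile that has reacted (changes below 5 percentage points count as none) (it falls / no change / it rises)

I turned that reading into one time, the nucleophile clock: the time in which the starting slope would use up the whole charge of electrophile, here 46.8 min. The clock runs inversely with nucleophile per litre. Wednesday's flask holds as much nucleophile per litre as the north-east run, so its clock is 46.8 min. Saturday's clock is 93.6 min, twice as long.

For M equivalents of nucleophile, time t and clock τ, I took E as the exponential of (M−1)/M times t/τ. The fraction of electrophile left is then (M−1)/(M·E−1).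

My curve for Saturday's left at 0.641 h⁻¹ of the charge. It reached a soft knee at 37.5 min, the time by which my curve had set free as much acid as the charge of solid base. Past that, I let each electrophile cost a second nucleophile. It crossed half reacted at 80.8 min. Paying twice, I set Saturday's level near 90.0%, with nucleophile as the limiting reagent in that sum. The same sum for Wednesday's exceeds the whole charge, so I drew no level below full reaction there.

The north-east reading lay past its knee, so I added no correction. At 2.0 h I got 87.2% for Wednesday's and 61.5% for Saturday's.

The forecast gave 86% (78% to 91%) for Wednesday's and 61% (51% to 67%) for Saturday's, each a little below mine . Its answer on raising the nucleophile was "it rises", and it said: “More nucleophile clearly raises conversion”.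

The flasks gave 85.4% on Wednesday's and 58.7% on Saturday's. On raising the nucleophile the answer was "it rises", by 27 percentage points.

    electrophile + nucleophile → acid set free + target (k = 0.0330 M⁻¹ min⁻¹)
    nucleophile + acid set free ⇌ protonated nucleophile, settled at all times (K = 180 M⁻¹)
    acid set free + free base ⇌ salt of the base, settled at all times (K = 1100 M⁻¹)
    solid base ⇌ free base, rate k4*(cs4 - [free base]) while solid is left; crystals form when [free base] > cs4 (solubility = 0.240 M, k = 0.0150 min⁻¹)
    free base + target ⇌ idle adduct, settled at all times (K = 3.60 M⁻¹)

Wednesday's stood higher because of its extra nucleophile: with Saturday's equivalents it gives 58.7%. On the clock, the asked time was 2.56 clocks for Wednesday's and 1.28 for Saturday's.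

For the neighbour of Saturday's charged with 6.00 equiv, the clock shrinks to 23.4 min, and the rule gives 98.8% reacted. That flask gives 98.8%.

The runs come from a simulation with made-up constants, and the scatter is random.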